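## Retrosynthetic overview

1. The target is a linear lignin-type tetramer, guaiacyl(β-O-4)syringyl(β-O-4)syringyl(β-5)guaiacyl-enal; its only ring, the trans-2,3-dihydrobenzofuran, is formed first.
2. The enal comes from an (E)-propenyl arene by cross-metathesis in the last step, so an inert propenyl group (from isoeugenol) survives every hydride and aldol step.
3. Each erythro arylglycerol β-aryl ether comes from phenol O-alkylation with a chloroacetyl oxazolidinone, an auxiliary-controlled anti-glycolate aldol with an acetoxybenzaldehyde, and LiBH4 reduction (done twice: ring B, then ring A).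
4. The dihydrobenzofuran comes from an oxidative radical β–5 cross-coupling of a camphorsultam sinapamide with isoeugenol, followed by phenol capture of the quinone methide; the sultam on the radical carbon sets C3 and, through trans closure, C2.

Assumption 1: the sultam directs the radical coupling to the Cα-Re face, as in its other non-chelated additions; if the sense proves opposite, the (1R)-(+)-sultam is used with no other change.
Assumption 2: (S)-4-benzyl-3-(chloroacetyl)oxazolidin-2-one and 4-acetoxy-3,5-dimethoxybenzaldehyde are taken as catalogue items.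

## Route

Step 1
Reactants: 1 (1S)-(−)-2,10-camphorsultam; 2 bromoacetyl bromide
Product: 3 N-(bromoacetyl)-(2R)-bornane-10,2-sultam
Conditions: NaH, THF, 0 °C; then 2, 0 °C → rt
Reagents that add atoms: none
Why: N-acylation of the sodium sultamide by the acid bromide, which reacts far faster than the alkyl bromide end; no stereocentre is formed.

Step 2
Reactants: 3 N-(bromoacetyl)-(2R)-bornane-10,2-sultam; 4 syringaldehyde
Product: 7 N-[(E)-sinapoyl]-(2R)-bornane-10,2-sultam, via phosphonium bromide 5 (not isolated), via phosphorus ylide 6 (not isolated)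
Conditions: PPh3, PhMe, rt; aq. Na2CO3; then 4, PhMe, 90 °C
Reagents that add atoms: none
Why: One-flask Wittig olefination; the imide-stabilised ylide tolerates the free phenol and gives the (E)-enoyl sultam under thermodynamic control.

Step 3
Reactants: 7 N-[(E)-sinapoyl]-(2R)-bornane-10,2-sultam; 8 (E)-isoeugenol
Product: 10 sultam amide of (2R,3R)-2-(4-hydroxy-3,5-dimethoxyphenyl)-7-methoxy-5-[(E)-prop-1-enyl]-2,3-dihydrobenzofuran-3-carboxylic acid, via quinone methide 9 (not isolated)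
Conditions: Ag2O (1.5 equiv), 8 (1.5 equiv, added over 4 h), CH2Cl2–acetone 2:1, rt, dark, N2
Reagents that add atoms: none
Why: Biomimetic oxidative phenol (radical–radical) β–5 cross-coupling, modelled on the sultam-directed dehydrodimerisation of ferulic amides: Ag2O oxidises both phenols, the sinapoyl radical bonds through its carbon alpha to the imide to C5 of the isoeugenol radical on the Cα-Re face (anti, s-cis N-acyl sultam conformer, one sulfonyl oxygen blocking the other face), and the rearomatised phenol adds to quinone methide 9 to close the ring with the 2-aryl group trans to the 3-acyl group.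

Step 4
Reactants: 10 sultam amide from step 3
Product: 11 4-[(2R,3S)-3-(hydroxymethyl)-7-methoxy-5-[(E)-prop-1-enyl]-2,3-dihydrobenzofuran-2-yl]-2,6-dimethoxyphenol
Conditions: LiBH4, THF–MeOH, 0 °C → rt
Reagents that add atoms: none
Why: Reductive cleavage of the N-acyl sultam to the primary alcohol with recovery of the auxiliary; C3 keeps its spatial arrangement (R becomes S only through the priority change), and removing the acidic C3–H before any base-mediated step prevents epimerisation or ring opening later.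

Step 5
Reactants: 11 phenylcoumaran phenol; 12 (S)-4-benzyl-3-(chloroacetyl)oxazolidin-2-one
Product: 13 (S)-4-benzyl-3-(aryloxyacetyl)oxazolidin-2-one whose aryloxy group is the phenoxide of 11
Conditions: K2CO3, NaI (10 mol%), MeCN, 40 °C
Reagents that add atoms: none
Why: Williamson etherification; K2CO3 deprotonates only the phenol, which displaces the halide of the activated α-halo imide by SN2 (iodide catalysis) while the primary alcohol stays free.

Step 6
Reactants: 13 aryloxyacetyl imide; 14 4-acetoxy-3,5-dimethoxybenzaldehyde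
Product: 17 (S)-4-benzyl-3-[(2R,3R)-3-(4-acetoxy-3,5-dimethoxyphenyl)-3-hydroxy-2-(aryloxy)propanoyl]oxazolidin-2-one, via silyl ether 15 (not isolated), via bis-silylated aldol adduct 16 (not isolated)
Conditions: MgCl2 (20 mol%), Et3N (3.5 equiv), TMSCl (3 equiv), EtOAc, rt; then citric acid, MeOH, rt
Reagents that add atoms: none
Why: Proposed new method: soft enolisation of the α-aryloxyacetyl imide by MgCl2/Et3N should give the chelated (Z)-magnesium enolate, which adds to the aldehyde through a boat transition state on the face away from the benzyl group and is turned over by O-silylation (the same TMSCl/Et3N masks the free CH2OH in situ), giving the anti (erythro) adduct with 2R,3R configuration; the closest known reaction is the magnesium-halide-catalysed direct anti-aldol of N-propionyl oxazolidinones with aromatic aldehydes.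

Step 7
Reactants: 17 anti-aldol adduct
Product: 18 (1R,2S)-1-(4-hydroxy-3,5-dimethoxyphenyl)-2-(aryloxy)propane-1,3-diol whose aryloxy group is the phenoxide of 11
Conditions: LiBH4, THF–MeOH, 0 °C
Reagents that add atoms: none
Why: LiBH4 reductive removal of the oxazolidinone gives the 1,3-diol without retro-aldol and reduces off the aryl acetate in the same operation, freeing the ring B phenol; both new stereocentres are untouched and the unit is now erythro (7R,8S).

Step 8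
Reactants: 18 trimer phenol; 12 (S)-4-benzyl-3-(chloroacetyl)oxazolidin-2-one
Product: 19 (S)-4-benzyl-3-(aryloxyacetyl)oxazolidin-2-one whose aryloxy group is the phenoxide of 18
Conditions: K2CO3, NaI (10 mol%), MeCN, 40 °C
Reagents that add atoms: none
Why: Williamson etherification as in step 5; only the ring B phenol is acidic enough to be alkylated in the presence of three alcohols.

Step 9
Reactants: 19 aryloxyacetyl imide; 20 4-acetoxy-3-methoxybenzaldehyde (vanillin acetate)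
Product: 23 (S)-4-benzyl-3-[(2R,3R)-3-(4-acetoxy-3-methoxyphenyl)-3-hydroxy-2-(aryloxy)propanoyl]oxazolidin-2-one, via tris-silyl ether 21 (not isolated), via tetrakis-silylated aldol adduct 22 (not isolated)
Conditions: MgCl2 (30 mol%), Et3N (6 equiv), TMSCl (5.5 equiv), EtOAc, rt; then citric acid, MeOH, rt
Reagents that add atoms: none
Why: Proposed new method: the same chelated magnesium-enolate anti-aldol as in step 6, with the three free hydroxyls masked in situ as TMS ethers, should set the ring A unit as 2R,3R (erythro) under control of the (S)-auxiliary; the closest known reaction is the magnesium-halide-catalysed direct anti-aldol of N-acyl oxazolidinones with aromatic aldehydes.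

Step 10
Reactants: 23 anti-aldol adduct
Product: 24 propenyl analogue of the target (CH3 in place of CHO)
Conditions: LiBH4, THF–MeOH, 0 °C
Reagents that add atoms: none
Why: LiBH4 reductive removal of the auxiliary to the 1,3-diol with concurrent reduction of the aryl acetate to the ring A phenol; no stereocentre is touched.

Step 11
Reactants: 24 propenyl tetramer; 25 (E)-crotonaldehyde
Product: 26 target CNP0192639.1
Conditions: second-generation Hoveyda–Grubbs catalyst (10 mol%), 25 (10 equiv), CH2Cl2–EtOAc, 40 °C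
Reagents that add atoms: none
Why: Olefin cross-metathesis of the electron-rich β-methylstyrene with the enal exchanges the CH–CH3 terminus for CH–CHO, giving the (E)-cinnamaldehyde under thermodynamic control with loss of volatile but-2-ene; the ruthenium carbene tolerates the phenol and alcohols and no stereocentre is involved.

## Compound list

1 | (1S)-(−)-2,10-camphorsultam, (2R)-bornane-10,2-sultam | CC1(C)[C@@H]2CC[C@]13CS(=O)(=O)N[C@@H]3C2 | starting material
2 | bromoacetyl bromide | BrCC(Br)=O | starting material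
3 | N-(bromoacetyl)-(2R)-bornane-10,2-sultam | CC1(C)[C@@H]2CC[C@]13CS(=O)(=O)N(C(=O)CBr)[C@@H]3C2 | intermediate
4 | syringaldehyde (4-hydroxy-3,5-dimethoxybenzaldehyde) | COc1cc(C=O)cc(OC)c1O | starting material
5 | [2-oxo-2-(sultam-N-yl)ethyl]triphenylphosphonium bromide | CC1(C)[C@@H]2CC[C@]13CS(=O)(=O)N(C(=O)C[P+](c4ccccc4)(c4ccccc4)c4ccccc4)[C@@H]3C2.[Br-] | intermediate
6 | N-[(triphenylphosphoranylidene)acetyl]-(2R)-bornane-10,2-sultam | CC1(C)[C@@H]2CC[C@]13CS(=O)(=O)N(C(=O)C=P(c4ccccc4)(c4ccccc4)c4ccccc4)[C@@H]3C2 | intermediate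
7 | N-[(E)-3-(4-hydroxy-3,5-dimethoxyphenyl)acryloyl]-(2R)-bornane-10,2-sultam | CC1(C)[C@@H]2CC[C@]13CS(=O)(=O)N(C(=O)/C=C/c4cc(OC)c(O)c(OC)c4)[C@@H]3C2 | intermediate
8 | (E)-isoeugenol, 2-methoxy-4-[(E)-prop-1-enyl]phenol | C/C=C/c1ccc(O)c(OC)c1 | starting material
9 | quinone methide: N-[(2S)-2-{2-hydroxy-3-methoxy-5-[(E)-prop-1-enyl]phenyl}-3-(3,5-dimethoxy-4-oxocyclohexa-2,5-dien-1-ylidene)propanoyl]-(2R)-bornane-10,2-sultam | CC1(C)[C@@H]2CC[C@]13CS(=O)(=O)N(C(=O)[C@@H](C=C4C=C(OC)C(=O)C(OC)=C4)c4cc(/C=C/C)cc(OC)c4O)[C@@H]3C2 | intermediate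
10 | N-{[(2R,3R)-2-(4-hydroxy-3,5-dimethoxyphenyl)-7-methoxy-5-[(E)-prop-1-enyl]-2,3-dihydrobenzofuran-3-yl]carbonyl}-(2R)-bornane-10,2-sultam (trans) | CC1(C)[C@@H]2CC[C@]13CS(=O)(=O)N(C(=O)[C@@H]4c5cc(/C=C/C)cc(OC)c5O[C@H]4c4cc(OC)c(O)c(OC)c4)[C@@H]3C2 | intermediate
11 | 4-[(2R,3S)-3-(hydroxymethyl)-7-methoxy-5-[(E)-prop-1-enyl]-2,3-dihydrobenzofuran-2-yl]-2,6-dimethoxyphenol (trans) | COc1cc([C@@H]2Oc3c(OC)cc(/C=C/C)cc3[C@H]2CO)cc(OC)c1O | intermediate
12 | (S)-4-benzyl-3-(chloroacetyl)oxazolidin-2-one | O=C(CCl)N1[C@@H](Cc2ccccc2)COC1=O | starting material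
13 | (S)-4-benzyl-3-({4-[(2R,3S)-3-(hydroxymethyl)-7-methoxy-5-[(E)-prop-1-enyl]-2,3-dihydrobenzofuran-2-yl]-2,6-dimethoxyphenoxy}acetyl)oxazolidin-2-one | COc1cc([C@@H]2Oc3c(OC)cc(/C=C/C)cc3[C@H]2CO)cc(OC)c1OCC(=O)N1[C@@H](Cc2ccccc2)COC1=O | intermediate
14 | 4-acetoxy-3,5-dimethoxybenzaldehyde (syringaldehyde acetate) | CC(=O)Oc1c(OC)cc(C=O)cc1OC | starting material
15 | O-trimethylsilyl ether of 13 (CH2OTMS) | COc1cc([C@@H]2Oc3c(OC)cc(/C=C/C)cc3[C@H]2CO[Si](C)(C)C)cc(OC)c1OCC(=O)N1[C@@H](Cc2ccccc2)COC1=O | intermediate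
16 | bis-O-trimethylsilyl ether of 17 (benzylic OTMS and CH2OTMS) | CC(=O)Oc1c(OC)cc([C@@H](O[Si](C)(C)C)[C@H](C(=O)N2[C@@H](Cc3ccccc3)COC2=O)Oc2c(OC)cc([C@@H]3Oc4c(OC)cc(/C=C/C)cc4[C@H]3CO[Si](C)(C)C)cc2OC)cc1OC | intermediate
17 | (S)-4-benzyl-3-[(2R,3R)-3-(4-acetoxy-3,5-dimethoxyphenyl)-3-hydroxy-2-{4-[(2R,3S)-3-(hydroxymethyl)-7-methoxy-5-[(E)-prop-1-enyl]-2,3-dihydrobenzofuran-2-yl]-2,6-dimethoxyphenoxy}propanoyl]oxazolidin-2-one (anti aldol) | CC(=O)Oc1c(OC)cc([C@@H](O)[C@H](C(=O)N2[C@@H](Cc3ccccc3)COC2=O)Oc2c(OC)cc([C@@H]3Oc4c(OC)cc(/C=C/C)cc4[C@H]3CO)cc2OC)cc1OC | intermediate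
18 | (1R,2S)-1-(4-hydroxy-3,5-dimethoxyphenyl)-2-{4-[(2R,3S)-3-(hydroxymethyl)-7-methoxy-5-[(E)-prop-1-enyl]-2,3-dihydrobenzofuran-2-yl]-2,6-dimethoxyphenoxy}propane-1,3-diol (erythro) | COc1cc([C@@H](O)[C@H](CO)Oc2c(OC)cc([C@@H]3Oc4c(OC)cc(/C=C/C)cc4[C@H]3CO)cc2OC)cc(OC)c1O | intermediate
19 | (S)-4-benzyl-3-(aryloxyacetyl)oxazolidin-2-one, aryloxy = phenoxide of 18 | COc1cc([C@@H](O)[C@H](CO)Oc2c(OC)cc([C@@H]3Oc4c(OC)cc(/C=C/C)cc4[C@H]3CO)cc2OC)cc(OC)c1OCC(=O)N1[C@@H](Cc2ccccc2)COC1=O | intermediate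
20 | 4-acetoxy-3-methoxybenzaldehyde (vanillin acetate) | CC(=O)Oc1ccc(C=O)cc1OC | starting material
21 | tris-O-trimethylsilyl ether of 19 | COc1cc([C@@H](O[Si](C)(C)C)[C@H](CO[Si](C)(C)C)Oc2c(OC)cc([C@@H]3Oc4c(OC)cc(/C=C/C)cc4[C@H]3CO[Si](C)(C)C)cc2OC)cc(OC)c1OCC(=O)N1[C@@H](Cc2ccccc2)COC1=O | intermediate
22 | tetrakis-O-trimethylsilyl ether of 23 | COc1cc([C@@H](O[Si](C)(C)C)[C@H](C(=O)N2[C@@H](Cc3ccccc3)COC2=O)Oc2c(OC)cc([C@@H](O[Si](C)(C)C)[C@H](CO[Si](C)(C)C)Oc3c(OC)cc([C@@H]4Oc5c(OC)cc(/C=C/C)cc5[C@H]4CO[Si](C)(C)C)cc3OC)cc2OC)ccc1OC(C)=O | intermediate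
23 | (S)-4-benzyl-3-[(2R,3R)-3-(4-acetoxy-3-methoxyphenyl)-3-hydroxy-2-(aryloxy)propanoyl]oxazolidin-2-one, aryloxy = phenoxide of 18 (anti aldol) | COc1cc([C@@H](O)[C@H](C(=O)N2[C@@H](Cc3ccccc3)COC2=O)Oc2c(OC)cc([C@@H](O)[C@H](CO)Oc3c(OC)cc([C@@H]4Oc5c(OC)cc(/C=C/C)cc5[C@H]4CO)cc3OC)cc2OC)ccc1OC(C)=O | intermediate
24 | (1R,2S)-1-(4-hydroxy-3-methoxyphenyl)-2-{4-[(1R,2S)-1,3-dihydroxy-2-{4-[(2R,3S)-3-(hydroxymethyl)-7-methoxy-5-[(E)-prop-1-enyl]-2,3-dihydrobenzofuran-2-yl]-2,6-dimethoxyphenoxy}propyl]-2,6-dimethoxyphenoxy}propane-1,3-diol | COc1cc([C@@H](O)[C@H](CO)Oc2c(OC)cc([C@@H](O)[C@H](CO)Oc3c(OC)cc([C@@H]4Oc5c(OC)cc(/C=C/C)cc5[C@H]4CO)cc3OC)cc2OC)ccc1O | intermediate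
25 | (E)-crotonaldehyde | C/C=C/C=O | starting material
26 | CNP0192639.1: as 24 with (E)-3-oxoprop-1-enyl at C5 of the dihydrobenzofuran | COc1cc([C@@H](O)[C@H](CO)Oc2c(OC)cc([C@@H](O)[C@H](CO)Oc3c(OC)cc([C@@H]4Oc5c(OC)cc(/C=C/C=O)cc5[C@H]4CO)cc3OC)cc2OC)ccc1O | target

## Step count and risks

Total steps: 11. Longest linear sequence: 11 (1 → 26).

Steps most likely to fail:

Step 3. Homodimerisation of 8, 4-O and β–β cross-products and over-oxidation of 10 compete, and facial control by the sultam may be incomplete (the minor C3 epimer is a separable diastereomer). Fallback: give up the auxiliary and the acyl oxidation level. Setting out from 8, horseradish peroxidase/H2O2 (acetone–pH 5 buffer, rt) cross-coupling with commercial sinapyl alcohol F1 gives the racemic trans-phenylcoumaran alcohol F2 in one step. F2 is resolved by preparative chromatography on a cellulose tris(3,5-dimethylphenylcarbamate) phase; the (2R,3S) enantiomer is 11, where the route is rejoined (steps 1, 2 and 4 are then not needed).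

Step 6. The magnesium anti-aldol is untested on an α-aryloxyacetyl imide and may give low anti selectivity or the wrong enolate face. Fallback: syn-aldol with the mirror-image auxiliary, then inversion at the benzylic carbon. Setting out from 10, K2CO3/NaI alkylation with (R)-4-benzyl-3-(chloroacetyl)oxazolidin-2-one F3 gives the imide F4, which has no free aliphatic hydroxyl. The established Bu2BOTf/iPr2NEt syn-aldol (CH2Cl2, −78 → 0 °C) with 14 gives the threo adduct F5 (2R,3S in the acyl chain). Mitsunobu inversion of its only free hydroxyl (4-nitrobenzoic acid, PPh3, DIAD, THF, 0 °C) gives the erythro 4-nitrobenzoate F6. Excess LiBH4 then cleaves sultam, oxazolidinone, aryl acetate and nitrobenzoate together and the route is rejoined at 18.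

Step 9. The same untested aldol is run on a larger substrate whose three hydroxyls must all be silylated in situ. Fallback: the same syn-aldol/inversion logic with isolable acetate protection. Setting out from 18, alkylation with F3 gives the imide F7, and Ac2O/pyridine caps its three hydroxyls to give the triacetate F8. Bu2BOTf/iPr2NEt syn-aldol with 20 gives the threo adduct F9, and Mitsunobu inversion with 4-nitrobenzoic acid gives the erythro ester F10. Excess LiBH4 (THF–MeOH) removes the auxiliary, all four acetates and the nitrobenzoate, and the route is rejoined at 24.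

## Further compounds

F1 | step 3 | sinapyl alcohol, 4-[(E)-3-hydroxyprop-1-enyl]-2,6-dimethoxyphenol | COc1cc(/C=C/CO)cc(OC)c1O
F2 | step 3 | racemic trans-4-[3-(hydroxymethyl)-7-methoxy-5-[(E)-prop-1-enyl]-2,3-dihydrobenzofuran-2-yl]-2,6-dimethoxyphenol (1:1 mixture of 2R,3S and 2S,3R) | COc1cc([C@@H]2Oc3c(OC)cc(/C=C/C)cc3[C@H]2CO)cc(OC)c1O.COc1cc([C@H]2Oc3c(OC)cc(/C=C/C)cc3[C@@H]2CO)cc(OC)c1O
F3 | step 6 | (R)-4-benzyl-3-(chloroacetyl)oxazolidin-2-one | O=C(CCl)N1[C@H](Cc2ccccc2)COC1=O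
F4 | step 6 | O-{2-[(R)-4-benzyl-2-oxooxazolidin-3-yl]-2-oxoethyl} ether of 10 | CC1(C)[C@@H]2CC[C@]13CS(=O)(=O)N(C(=O)[C@@H]4c5cc(/C=C/C)cc(OC)c5O[C@H]4c4cc(OC)c(OCC(=O)N6[C@H](Cc7ccccc7)COC6=O)c(OC)c4)[C@@H]3C2
F5 | step 6 | syn-aldol adduct of F4 with 14, (2R,3S)-3-(4-acetoxy-3,5-dimethoxyphenyl)-3-hydroxy-2-(aryloxy)propanoyl imide of the (R)-auxiliary | CC1(C)[C@@H]2CC[C@]13CS(=O)(=O)N(C(=O)[C@@H]4c5cc(/C=C/C)cc(OC)c5O[C@H]4c4cc(OC)c(O[C@@H](C(=O)N6[C@H](Cc7ccccc7)COC6=O)[C@@H](O)c6cc(OC)c(OC(C)=O)c(OC)c6)c(OC)c4)[C@@H]3C2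
F6 | step 6 | 4-nitrobenzoate of the C3-inverted (2R,3R) adduct | CC1(C)[C@@H]2CC[C@]13CS(=O)(=O)N(C(=O)[C@@H]4c5cc(/C=C/C)cc(OC)c5O[C@H]4c4cc(OC)c(O[C@@H](C(=O)N6[C@H](Cc7ccccc7)COC6=O)[C@H](OC(=O)c6ccc(cc6)[N+](=O)[O-])c6cc(OC)c(OC(C)=O)c(OC)c6)c(OC)c4)[C@@H]3C2
F7 | step 9 | (R)-4-benzyl-3-(aryloxyacetyl)oxazolidin-2-one, aryloxy = phenoxide of 18 | COc1cc([C@@H](O)[C@H](CO)Oc2c(OC)cc([C@@H]3Oc4c(OC)cc(/C=C/C)cc4[C@H]3CO)cc2OC)cc(OC)c1OCC(=O)N1[C@H](Cc2ccccc2)COC1=O
F8 | step 9 | tri-O-acetate of F7 | COc1cc([C@@H](OC(C)=O)[C@H](COC(C)=O)Oc2c(OC)cc([C@@H]3Oc4c(OC)cc(/C=C/C)cc4[C@H]3COC(C)=O)cc2OC)cc(OC)c1OCC(=O)N1[C@H](Cc2ccccc2)COC1=O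
F9 | step 9 | syn-aldol adduct of F8 with 20, (2R,3S)-3-(4-acetoxy-3-methoxyphenyl)-3-hydroxy-2-(aryloxy)propanoyl imide of the (R)-auxiliary | COc1cc([C@H](O)[C@H](C(=O)N2[C@H](Cc3ccccc3)COC2=O)Oc2c(OC)cc([C@@H](OC(C)=O)[C@H](COC(C)=O)Oc3c(OC)cc([C@@H]4Oc5c(OC)cc(/C=C/C)cc5[C@H]4COC(C)=O)cc3OC)cc2OC)ccc1OC(C)=O
F10 | step 9 | 4-nitrobenzoate of the C3-inverted (2R,3R) adduct | COc1cc([C@@H](OC(=O)c2ccc(cc2)[N+](=O)[O-])[C@H](C(=O)N2[C@H](Cc3ccccc3)COC2=O)Oc2c(OC)cc([C@@H](OC(C)=O)[C@H](COC(C)=O)Oc3c(OC)cc([C@@H]4Oc5c(OC)cc(/C=C/C)cc5[C@H]4COC(C)=O)cc3OC)cc2OC)ccc1OC(C)=O
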